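**Retrosynthetic overview**
1. Ring numbering follows the systematic name: C1 (alkene carbon bearing CO2H), C2 (=CH), C3, C4, C5 (C=CH2), C6 (CHOH), C7, C8 (CMe2), C9, C10 (CH–O–isovaleryl), C11. Target 15 comes from its tert-butyl ester 13 by one deprotection.
2. Key disconnection C6–C7: the eleven-membered carbocycle, the only ring, opens to the acyclic iodo enal 11. In the forward sense a cobalt/chromium radical–polar crossover turns the neopentyl iodide carbon C7 into an alkylchromium. This adds to the C6 aldehyde, closing the ring and setting C6 with every other group already in place.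
3. Enabling feature: C7 is a CH2 next to the quaternary C8, so it has no β-hydrogen, forms a weak C–Co bond and benefits from the gem-dialkyl effect. C6 is the carbonyl carbon of a 2-alkylacrolein whose C5=CH2 is the exocyclic methylene. C8 must sit at a corner of the eleven-membered ring, and the local twofold axis through that corner maps C10 on C6 and relays the configuration. The in-ring cis C1=C2 bond folds the chain.
4. Compound 11 comes from acrylate 8 by cross metathesis with hex-5-enal (E enoate C1=C2) and α-methylenation (C5=CH2). Compound 8 comes from 4-iodo-3,3-dimethylbutanal by catalytic asymmetric 2-(alkoxycarbonyl)allylation (sets C10) and acylation.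
5. Ring order: one ring only, formed in step 7. Step 8 frees the acid.

Key step: step 7

Remark: compounds 1, 4, 7 and 9 are taken as commercial. The descriptor at the acyloxy carbon reads R while iodine (or chromium) is in the molecule and S afterwards, with no change of the spatial arrangement.

Step 1
Reactants: 1 2,2-dimethylpent-4-en-1-ol
Product: 2 5-iodo-4,4-dimethylpent-1-ene
Conditions: I2, PPh3, imidazole, toluene, 80 °C
Reagents that add atoms: iodine, II
Why: Appel-type iodination through the alkoxyphosphonium salt, which is slow at the neopentyl carbon but should be clean on heating because no carbocation forms and so no 1,2-shift occurs.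

Step 2
Reactants: 2 5-iodo-4,4-dimethylpent-1-ene
Product: 3 4-iodo-3,3-dimethylbutanal
Conditions: OsO4 (2 mol %), NaIO4 (4 equiv), 2,6-lutidine, 1,4-dioxane/H2O 3:1, rt
Reagents that add atoms: sodium periodate, [Na+].[O-]I(=O)(=O)=O (aldehyde oxygen, relayed by OsO4)
Why: Lemieux–Johnson cleavage (osmium-catalysed dihydroxylation, then periodate glycol cleavage) removes the terminal CH2 and is preferred to ozone or peracids because periodate leaves the alkyl iodide untouched.

Step 3
Reactants: 3 4-iodo-3,3-dimethylbutanal; 4 tert-butyl 2-(bromomethyl)prop-2-enoate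
Product: 6 tert-butyl (4R)-4-hydroxy-7-iodo-6,6-dimethyl-2-methylideneheptanoate, via silyl ether 5 (not isolated)
Conditions: CrCl2 (10 mol %), tridentate C2-symmetric bis(oxazolinyl)carbazole ligand (12 mol %, the antipode that gives Re-face attack), i-Pr2NEt (30 mol %), Mn (2 equiv), TMSCl (2 equiv), THF, rt; then aq. citric acid, THF, 0 °C
Reagents that add atoms: chlorotrimethylsilane, C[Si](C)(C)Cl (silyl group of 5 only)
Why: Catalytic asymmetric Nozaki–Hiyama–Kishi allylation, in which the allylchromium from 4 adds inside the chiral chromium complex through a chair-like transition state to the Re face of 3 and so sets C10, while the neopentyl iodide is inert to divalent chromium without cobalt and the tert-butyl ester keeps the γ-hydroxy ester from lactonising.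

Step 4
Reactants: 6 tert-butyl (4R)-4-hydroxy-7-iodo-6,6-dimethyl-2-methylideneheptanoate; 7 3-methylbutanoyl chloride
Product: 8 tert-butyl (4R)-7-iodo-6,6-dimethyl-2-methylidene-4-[(3-methylbutanoyl)oxy]heptanoate
Conditions: pyridine, DMAP (10 mol %), CH2Cl2, 0 °C to rt
Reagents that add atoms: none
Why: DMAP-catalysed O-acylation under non-basic conditions installs the isovalerate early, leaves the carbinol centre untouched, avoids alkoxide attack on the iodide and removes any later risk of γ-lactone formation.

Step 5
Reactants: 8 tert-butyl (4R)-7-iodo-6,6-dimethyl-2-methylidene-4-[(3-methylbutanoyl)oxy]heptanoate; 9 hex-5-enal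
Product: 10 tert-butyl (2E)-2-{(2R)-5-iodo-4,4-dimethyl-2-[(3-methylbutanoyl)oxy]pentyl}-7-oxohept-2-enoate
Conditions: 9 (3 equiv), second-generation Hoveyda–Grubbs catalyst (10 mol % in two portions), 1,4-benzoquinone (10 mol %), toluene, 60 °C
Reagents that add atoms: none
Why: Olefin cross metathesis of a reactive terminal alkene with a slow 1,1-disubstituted acrylate should give the cross product selectively, and reversible metathesis should place the new chain trans to the ester (E), which is the geometry of the target.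

Step 6
Reactants: 10 tert-butyl (2E)-2-{(2R)-5-iodo-4,4-dimethyl-2-[(3-methylbutanoyl)oxy]pentyl}-7-oxohept-2-enoate
Product: 11 tert-butyl (2E)-6-formyl-2-{(2R)-5-iodo-4,4-dimethyl-2-[(3-methylbutanoyl)oxy]pentyl}hepta-2,6-dienoate
Conditions: 37 % aq. CH2O, pyrrolidine (20 mol %), propionic acid (20 mol %), i-PrOH, 45 °C
Reagents that add atoms: formaldehyde, C=O
Why: Organocatalytic Mannich condensation–elimination (α-methylenation of an aldehyde through its enamine) installs C5=CH2 without strong base, and the neopentyl iodide, both esters and the trisubstituted enoate should not react with the secondary amine.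

Step 7
Reactants: 11 tert-butyl (2E)-6-formyl-2-{(2R)-5-iodo-4,4-dimethyl-2-[(3-methylbutanoyl)oxy]pentyl}hepta-2,6-dienoate
Product: 13 tert-butyl (1E,6S,10S)-6-hydroxy-8,8-dimethyl-5-methylidene-10-[(3-methylbutanoyl)oxy]cycloundec-1-ene-1-carboxylate, via alkylchromium dichloride 12 (not isolated)
Conditions: CrCl2 (25 equiv, 0.05 M), cobalt phthalocyanine Co(C32H16N8) (10 mol %), DMF, 30 °C; 11 added by syringe pump over 15 h, final 2 mM; aq. sodium potassium tartrate work-up
Reagents that add atoms: chromium dichloride, [Cr+2].[Cl-].[Cl-] (metal of 12 only)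
Why: Proposed new method: divalent chromium reduces the cobalt phthalocyanine to monovalent cobalt, which takes up the neopentyl iodide; the C7–Co bond, strained by the adjacent quaternary C8, should homolyse at once, the primary C7 radical should be trapped by the 0.05 M excess of divalent chromium faster than it adds to C2 or to the methylene on C5 or abstracts an allylic hydrogen from C11, and the alkylchromium 12 then adds to the chromium-bound C6 aldehyde. The closest known reaction types are the bimolecular cobalt-catalysed alkylchromium addition to aldehydes and the Nozaki–Hiyama–Kishi macrocyclisations of alkenyl and allyl halides; what is new is an unactivated alkyl iodide closing a medium ring. The eleven-membered ring closes in the 11-exo-trig mode on the carbonyl carbon. The new centre C6 is controlled by C10: the gem-dimethyl carbon C8 can only occupy a corner of the forming ring, the local twofold axis through that corner maps C10 on C6, and only Si-face attack, which gives (6S), lets both the acyloxy group and the bulky chromium alkoxide point outwards. The step needs the aldehyde over the two ester carbonyls (including the isovalerate carbonyl six atoms from C7), 1,2- over 1,4-addition and ring closure over oligomerisation; the first two are inherent in trivalent alkylchromium reagents, and the last is secured by slow addition to 2 mM, by the gem-dialkyl effect of C8 and by the in-ring cis C1=C2 bond and the sp2 atoms C5 and C6, which fold the chain and remove transannular hydrogens.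

Step 8
Reactants: 13 tert-butyl (1E,6S,10S)-6-hydroxy-8,8-dimethyl-5-methylidene-10-[(3-methylbutanoyl)oxy]cycloundec-1-ene-1-carboxylate
Product: 15 (1E,6S,10S)-6-hydroxy-8,8-dimethyl-5-methylidene-10-[(3-methylbutanoyl)oxy]cycloundec-1-ene-1-carboxylic acid, via bis-silyl derivative 14 (not isolated)
Conditions: TMSOTf (4 equiv), 2,6-lutidine (6 equiv), CH2Cl2, 0 °C; then aq. citric acid, THF, 0 °C
Reagents that add atoms: trimethylsilyl trifluoromethanesulfonate, C[Si](C)(C)OS(=O)(=O)C(F)(F)F (silyl groups of 14 only)
Why: Silyl-triflate-mediated tert-butyl ester cleavage (O-silylation, loss of isobutene to the buffer base) runs without protic acid while the allylic alcohol is masked in situ as its silyl ether, so that the mild hydrolysis should release acid and alcohol with the isovalerate, both alkenes and both stereocentres untouched.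

**Compound list**
1 | 2,2-dimethylpent-4-en-1-ol | C=CCC(C)(C)CO | starting material
2 | 5-iodo-4,4-dimethylpent-1-ene | C=CCC(C)(C)CI | intermediate
3 | 4-iodo-3,3-dimethylbutanal | O=CCC(C)(C)CI | intermediate
4 | tert-butyl 2-(bromomethyl)prop-2-enoate | C=C(CBr)C(=O)OC(C)(C)C | starting material
5 | tert-butyl (4R)-7-iodo-6,6-dimethyl-2-methylidene-4-[(trimethylsilyl)oxy]heptanoate | C=C(C(=O)OC(C)(C)C)C[C@@H](O[Si](C)(C)C)CC(C)(C)CI | intermediate
6 | tert-butyl (4R)-4-hydroxy-7-iodo-6,6-dimethyl-2-methylideneheptanoate | C=C(C(=O)OC(C)(C)C)C[C@@H](O)CC(C)(C)CI | intermediate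
7 | 3-methylbutanoyl chloride | CC(C)CC(=O)Cl | starting material
8 | tert-butyl (4R)-7-iodo-6,6-dimethyl-2-methylidene-4-[(3-methylbutanoyl)oxy]heptanoate | C=C(C(=O)OC(C)(C)C)C[C@@H](OC(=O)CC(C)C)CC(C)(C)CI | intermediate
9 | hex-5-enal | C=CCCCC=O | starting material
10 | tert-butyl (2E)-2-{(2R)-5-iodo-4,4-dimethyl-2-[(3-methylbutanoyl)oxy]pentyl}-7-oxohept-2-enoate | O=CCCC/C=C(/C(=O)OC(C)(C)C)C[C@@H](OC(=O)CC(C)C)CC(C)(C)CI | intermediate
11 | tert-butyl (2E)-6-formyl-2-{(2R)-5-iodo-4,4-dimethyl-2-[(3-methylbutanoyl)oxy]pentyl}hepta-2,6-dienoate | O=CC(=C)CC/C=C(/C(=O)OC(C)(C)C)C[C@@H](OC(=O)CC(C)C)CC(C)(C)CI | intermediate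
12 | alkylchromium dichloride from 11 (C–I replaced by C–CrCl2, solvated by DMF) | O=CC(=C)CC/C=C(/C(=O)OC(C)(C)C)C[C@@H](OC(=O)CC(C)C)CC(C)(C)C[Cr](Cl)Cl | intermediate
13 | tert-butyl (1E,6S,10S)-6-hydroxy-8,8-dimethyl-5-methylidene-10-[(3-methylbutanoyl)oxy]cycloundec-1-ene-1-carboxylate | C=C1CC/C=C(/C(=O)OC(C)(C)C)C[C@@H](OC(=O)CC(C)C)CC(C)(C)C[C@@H]1O | intermediate
14 | trimethylsilyl (1E,6S,10S)-8,8-dimethyl-5-methylidene-10-[(3-methylbutanoyl)oxy]-6-[(trimethylsilyl)oxy]cycloundec-1-ene-1-carboxylate | C=C1CC/C=C(/C(=O)O[Si](C)(C)C)C[C@@H](OC(=O)CC(C)C)CC(C)(C)C[C@@H]1O[Si](C)(C)C | intermediate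
15 | (1E,6S,10S)-6-hydroxy-8,8-dimethyl-5-methylidene-10-[(3-methylbutanoyl)oxy]cycloundec-1-ene-1-carboxylic acid | C=C1CC/C=C(/C(=O)O)C[C@@H](OC(=O)CC(C)C)CC(C)(C)C[C@@H]1O | target

**Total step count:** 8. **Longest linear sequence:** 8 steps (1 to 15).

**Steps most likely to fail**

Step 7.
- What may go wrong: bimolecular addition and protonolysis of the alkylchromium may outrun closure of the medium ring. The relay from C10 to C6 may also give poor facial selectivity.
- The fallback sets out from 8 and 9 and comes back at 13. It makes the same C–C bond bimolecularly and closes the ring at the alkene.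
- Compound 9 is methylenated as in step 6 to 2-methylidenehex-5-enal F1.
- The known bimolecular cobalt-catalysed alkylchromium addition of 8 to F1 (CrCl2, cobalt phthalocyanine, DMF) should give tert-butyl (4S)-8-hydroxy-6,6-dimethyl-2,9-dimethylidene-4-[(3-methylbutanoyl)oxy]tridec-12-enoate as a carbinol epimer mixture F2.
- Dess–Martin oxidation gives tert-butyl (4S)-6,6-dimethyl-2,9-dimethylidene-4-[(3-methylbutanoyl)oxy]-8-oxotridec-12-enoate F3.
- Corey–Bakshi–Shibata reduction with the (R)-methyl oxazaborolidine and catecholborane, with the alkenyl side acting as the large group, should give tert-butyl (4S,8S)-8-hydroxy-6,6-dimethyl-2,9-dimethylidene-4-[(3-methylbutanoyl)oxy]tridec-12-enoate F4.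
- Ring-closing metathesis under high dilution with the second-generation Hoveyda–Grubbs catalyst closes C1=C2 to 13.

Step 5.
- What may go wrong: the hindered 1,1-disubstituted acrylate may fail to engage, so that self-metathesis of the terminal alkene dominates. The alkene geometry may also erode.
- The fallback sets out from 6 and comes back at 10. It makes the metathesis intramolecular through a temporary silicon tether.
- Compound 6, dichlorodi(propan-2-yl)silane and hex-5-en-1-ol (imidazole, CH2Cl2) give tert-butyl (4R)-4-{[(hex-5-en-1-yloxy)di(propan-2-yl)silyl]oxy}-7-iodo-6,6-dimethyl-2-methylideneheptanoate F5.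
- Ring-closing metathesis should give the cyclic silaketal tert-butyl (8E,11R)-11-(3-iodo-2,2-dimethylpropyl)-2,2-di(propan-2-yl)-1,3-dioxa-2-silacycloundec-8-ene-9-carboxylate F6, in which the ring enforces the in-ring cis alkene.
- HF·pyridine gives tert-butyl (2E)-7-hydroxy-2-[(2R)-2-hydroxy-5-iodo-4,4-dimethylpentyl]hept-2-enoate F7.
- TEMPO/PhI(OAc)2 oxidises only the primary alcohol, giving tert-butyl (2E)-2-[(2R)-2-hydroxy-5-iodo-4,4-dimethylpentyl]-7-oxohept-2-enoate F8.
- Acylation with 7 as in step 4 gives 10.

Step 8.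
- What may go wrong: the allylic C6 oxygen may ionise, or the silyl triflate may induce transannular attack during the ester cleavage.
- The fallback sets out from 11 and comes back at 15. It exchanges the ester before any allylic alcohol exists.
- Trifluoroacetic acid in CH2Cl2 at 0 °C converts 11 into (2E)-6-formyl-2-{(2R)-5-iodo-4,4-dimethyl-2-[(3-methylbutanoyl)oxy]pentyl}hepta-2,6-dienoic acid F9.
- EDC/DMAP and 2-(trimethylsilyl)ethanol give its 2-(trimethylsilyl)ethyl ester F10.
- Ring closure as in step 7 gives 2-(trimethylsilyl)ethyl (1E,6S,10S)-6-hydroxy-8,8-dimethyl-5-methylidene-10-[(3-methylbutanoyl)oxy]cycloundec-1-ene-1-carboxylate F11.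
- Fluoride (tris(dimethylamino)sulfonium difluorotrimethylsilicate, DMF, 0 °C) releases 15 under neutral conditions.

**Further compounds**
F1 | step 7 | 2-methylidenehex-5-enal | C=CCCC(=C)C=O
F2 | step 7 | tert-butyl (4S)-8-hydroxy-6,6-dimethyl-2,9-dimethylidene-4-[(3-methylbutanoyl)oxy]tridec-12-enoate (C8 epimers) | C=C(C(=O)OC(C)(C)C)C[C@@H](OC(=O)CC(C)C)CC(C)(C)CC(O)C(=C)CCC=C
F3 | step 7 | tert-butyl (4S)-6,6-dimethyl-2,9-dimethylidene-4-[(3-methylbutanoyl)oxy]-8-oxotridec-12-enoate | C=C(C(=O)OC(C)(C)C)C[C@@H](OC(=O)CC(C)C)CC(C)(C)CC(=O)C(=C)CCC=C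
F4 | step 7 | tert-butyl (4S,8S)-8-hydroxy-6,6-dimethyl-2,9-dimethylidene-4-[(3-methylbutanoyl)oxy]tridec-12-enoate | C=C(C(=O)OC(C)(C)C)C[C@@H](OC(=O)CC(C)C)CC(C)(C)C[C@@H](C(=C)CCC=C)O
F5 | step 5 | tert-butyl (4R)-4-{[(hex-5-en-1-yloxy)di(propan-2-yl)silyl]oxy}-7-iodo-6,6-dimethyl-2-methylideneheptanoate | C=C(C(=O)OC(C)(C)C)C[C@@H](O[Si](C(C)C)(C(C)C)OCCCCC=C)CC(C)(C)CI
F6 | step 5 | tert-butyl (8E,11R)-11-(3-iodo-2,2-dimethylpropyl)-2,2-di(propan-2-yl)-1,3-dioxa-2-silacycloundec-8-ene-9-carboxylate | CC(C)[Si]1(C(C)C)OCCCC/C=C(/C(=O)OC(C)(C)C)C[C@H](CC(C)(C)CI)O1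
F7 | step 5 | tert-butyl (2E)-7-hydroxy-2-[(2R)-2-hydroxy-5-iodo-4,4-dimethylpentyl]hept-2-enoate | OCCCC/C=C(/C(=O)OC(C)(C)C)C[C@@H](O)CC(C)(C)CI
F8 | step 5 | tert-butyl (2E)-2-[(2R)-2-hydroxy-5-iodo-4,4-dimethylpentyl]-7-oxohept-2-enoate | O=CCCC/C=C(/C(=O)OC(C)(C)C)C[C@@H](O)CC(C)(C)CI
F9 | step 8 | (2E)-6-formyl-2-{(2R)-5-iodo-4,4-dimethyl-2-[(3-methylbutanoyl)oxy]pentyl}hepta-2,6-dienoic acid | O=CC(=C)CC/C=C(/C(=O)O)C[C@@H](OC(=O)CC(C)C)CC(C)(C)CI
F10 | step 8 | 2-(trimethylsilyl)ethyl (2E)-6-formyl-2-{(2R)-5-iodo-4,4-dimethyl-2-[(3-methylbutanoyl)oxy]pentyl}hepta-2,6-dienoate | O=CC(=C)CC/C=C(/C(=O)OCC[Si](C)(C)C)C[C@@H](OC(=O)CC(C)C)CC(C)(C)CI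
F11 | step 8 | 2-(trimethylsilyl)ethyl (1E,6S,10S)-6-hydroxy-8,8-dimethyl-5-methylidene-10-[(3-methylbutanoyl)oxy]cycloundec-1-ene-1-carboxylate | C=C1CC/C=C(/C(=O)OCC[Si](C)(C)C)C[C@@H](OC(=O)CC(C)C)CC(C)(C)C[C@@H]1O
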